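**Retrosynthetic overview**

1. Numbering: bicyclo[3.2.1]octane C1 (bridgehead, isobutyryl C9), C2 (CMe2), C3 (CH‑prenyl), C4 (CH2), C5 (bridgehead, prenyl), C6 (carbinol), C7 (ketone), C8 (bridging ketone); side chain C10(=O)–C11=C12–C13(OH)Me2. The same numbers are used for the corresponding atoms of the precursors, and all descriptors refer to this numbering.
2. Feature: the bridge C4–C3–C2 is a prenyl unit on C5 that is tied through its tertiary carbon C2 to the acyl‑bearing carbon C1. The five‑membered ring C1–C7–C6–C5–C8 with two prenyl groups on C5 is therefore the achiral hop triketone cohulupone, whose prenyl groups are enantiotopic.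
3. Endgame disconnections: C13–CH3 (MeTi(OiPr)3 on a methyl ketone), C10–C13 enedione (singlet‑oxygen opening of a 5‑methyl‑2‑furyl group), C6–C10 (furylcerium addition to the C6 ketone, done before the radical step because a free 1,2‑dione would not survive stannyl radicals), C3 prenyl (radical allylation of the C3 selenide, then cross‑metathesis).
4. Key disconnection C1–C2: opening of a prenyl seleniranium ion by the triketone carbon of cohulupone under a chiral copper bis(oxazoline) complex, which closes the six‑membered ring C1–C2–C3–C4–C5–C8 and selects one prenyl group.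
5. Cohulupone comes from 6‑methylhept‑5‑en‑2‑one by Claisen acylation, oxalate annulation and C‑prenylation. Ring order: five‑membered ring (step 2), then six‑membered ring (step 4).

Key step: step 4

Assumption 1: the sense of induction in step 4 cannot be derived from precedent; the ligand enantiomer that leads to 11 is assigned from the first run.
Assumption 2: the target is treated as the open‑chain (Z)‑γ‑hydroxy enone of the given SMILES; its cyclic hemiketal tautomer (C13–OH onto C10) is not counted as a separate compound.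

**Step 1**
Reactants: 1 6‑methylhept‑5‑en‑2‑one; 2 methyl 2‑methylpropanoate
Product: 3 2,9‑dimethyldec‑8‑ene‑3,5‑dione
Conditions: NaH (2.2 equiv), THF, reflux, slow addition of 1; then cold aq. HCl
Reagents that add atoms: none
Why: Crossed Claisen condensation in which the sodium enolate formed at the methyl group of 1 is acylated by 2 and deprotonation of the new central CH2 drives the equilibrium, while 2 cannot give a stable self‑condensation product because that would lack an acidic hydrogen; no stereocentre is formed.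

**Step 2**
Reactants: 3 2,9‑dimethyldec‑8‑ene‑3,5‑dione; 4 diethyl oxalate
Product: 6 4‑hydroxy‑5‑(2‑methylpropanoyl)‑2‑(3‑methylbut‑2‑en‑1‑yl)cyclopent‑4‑ene‑1,3‑dione, via oxalyl triketo ester 5 (not isolated)
Conditions: NaOEt (3 equiv), EtOH, 0 °C → reflux; then cold 1 M HCl
Reagents that add atoms: none
Why: Claisen condensation of the diketone anion with diethyl oxalate at its central carbon followed by Dieckmann‑type closure of the prenyl‑bearing α‑methylene onto the oxalyl ester (the classical oxalate annulation of ketones to cyclopentane‑1,2,4‑triones) forms the five‑membered ring; closure through this methylene and not the isopropyl methine is expected because it is less hindered and only its product can be deprotonated twice, and the enolisable stereocentre at the prenyl‑bearing ring carbon is erased in step 3.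

**Step 3**
Reactants: 6 4‑hydroxy‑5‑(2‑methylpropanoyl)‑2‑(3‑methylbut‑2‑en‑1‑yl)cyclopent‑4‑ene‑1,3‑dione; 7 1‑bromo‑3‑methylbut‑2‑ene
Product: 8 cohulupone (4‑hydroxy‑5‑(2‑methylpropanoyl)‑2,2‑bis(3‑methylbut‑2‑en‑1‑yl)cyclopent‑4‑ene‑1,3‑dione)
Conditions: KOH (2.2 equiv), H2O, 0 °C; 7 (1.2 equiv), 0 °C → rt; then cold dil. HCl
Reagents that add atoms: none
Why: C‑alkylation of the dianion, in which the second deprotonation (after the acidic acyl‑triketone enol) takes place at the ring CH that carries the prenyl group and this less stabilised carbon is alkylated by the allylic bromide in water, where hydrogen bonding to the enolate oxygens disfavours O‑alkylation; the alkylated carbon ends with two identical prenyl groups, so 8 is achiral.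

**Step 4**
Reactants: 8 cohulupone; 9 N‑(phenylselanyl)phthalimide
Product: 11 (1R,3R,5R)‑2,2‑dimethyl‑5‑(3‑methylbut‑2‑en‑1‑yl)‑1‑(2‑methylpropanoyl)‑3‑(phenylselanyl)bicyclo[3.2.1]octane‑6,7,8‑trione, via seleniranium ion 10 (not isolated)
Conditions: 9 (1.05 equiv), Cu(OTf)2 (10 mol %), 2,2'‑(propane‑2,2‑diyl)bis(4‑tert‑butyl‑4,5‑dihydro‑1,3‑oxazole) (11 mol %, using the enantiomer that gives the 1R,5R core), 4 Å MS, CH2Cl2, −40 → 0 °C
Reagents that add atoms: none
Why: Proposed new method: chelation of the acyl‑triketone of 8 to the cationic copper bis(oxazoline) complex gives a chiral copper enolate and a trace of triflic acid, which activates 9 so that PhSe+ is passed reversibly (also by way of the C1‑selenenylated triketone) to a prenyl alkene to give seleniranium ion 10, and the enolate carbon C1 then opens 10 at its tertiary carbon C2. The closest known reaction types are the Lewis‑acid‑promoted phenylseleno‑carbocyclisation of alkenyl β‑dicarbonyl compounds with 9, the iodonium‑triggered closure of bicyclo[3.3.1]nonane cores from prenylated dearomatised acylphloroglucinols and the titanium‑TADDOLate‑catalysed enantioselective iodocarbocyclisation of alkenyl malonates, none of which has to choose between two enantiotopic alkenes. The six‑membered ring C1–C2–C3–C4–C5–C8 closes by 6‑endo (Markovnikov) opening of the seleniranium ion through a chair. C1 and C5 are fixed together by the choice of prenyl group, which is a choice of enolate face because each prenyl group can only reach the face of the planar ring on which it lies, and this face is to be selected by the tert‑butyl groups of the ligand on the copper chelate, the controller being placed on the nucleophile because seleniranium ions exchange between alkenes and nothing is decided before the C–C bond forms; C3 follows from anti opening in the chair (selenium equatorial) and is reset in step 7. The step needs C‑ and not O‑alkylation: enol ethers formed through the oxygen on C8 are β‑seleno tertiary ethers of a very acidic enol and should re‑ionise under the acid, whereas 11 is no longer enolisable and accumulates, and the two identical prenyl groups and the single nucleophilic carbon of 8 leave the facial choice as the only open variable.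

**Step 5**
Reactants: 11 selenide trione; 12 2‑methylfuran
Product: 13 (1R,3R,5S,6S)‑6‑hydroxy‑2,2‑dimethyl‑5‑(3‑methylbut‑2‑en‑1‑yl)‑6‑(5‑methylfuran‑2‑yl)‑1‑(2‑methylpropanoyl)‑3‑(phenylselanyl)bicyclo[3.2.1]octane‑7,8‑dione
Conditions: 12 (1.3 equiv), n‑BuLi, THF, 0 °C; CeCl3, THF, −78 °C; then 11, −78 °C; aq. NH4Cl at −78 °C
Reagents that add atoms: none
Why: 1,2‑Addition of a weakly basic organocerium reagent to a non‑enolisable 1,2‑dione, in which C6 should be chosen over C7 because C7 lies beside the fully substituted C1 whose isobutyryl group is pressed toward it by the C2 gem‑dimethyl group, and the nucleophile should enter from the exo face (the side of the one‑carbon bridge C8) because the endo face is the concave side under the C2–C4 bridge, which places the furyl group exo and the hydroxyl endo (6S); the low temperature and the cerium counter‑ion are there to stop retro‑aldol opening of the C6 alkoxide.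

**Step 6**
Reactants: 13 furyl carbinol
Product: 14 (1R,3R,5S,6S)‑2,2‑dimethyl‑5‑(3‑methylbut‑2‑en‑1‑yl)‑6‑(5‑methylfuran‑2‑yl)‑1‑(2‑methylpropanoyl)‑3‑(phenylselanyl)‑6‑[(trimethylsilyl)oxy]bicyclo[3.2.1]octane‑7,8‑dione
Conditions: N‑(trimethylsilyl)imidazole (3 equiv), CH2Cl2, rt → 40 °C
Reagents that add atoms: N‑(trimethylsilyl)imidazole, C[Si](C)(C)n1ccnc1
Why: Silylation of the hindered tertiary hydroxyl with a strong neutral trimethylsilyl donor that does not enolise the isobutyryl ketone; the silyl ether blocks retro‑aldol opening on heating, screens the endo face of C3 in step 7 and prevents Achmatowicz‑type hemiketal closure in step 9, and no stereocentre is touched.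

**Step 7**
Reactants: 14 silyl ether selenide
Product: 15 (1R,3R,5S,6S)‑2,2‑dimethyl‑5‑(3‑methylbut‑2‑en‑1‑yl)‑6‑(5‑methylfuran‑2‑yl)‑1‑(2‑methylpropanoyl)‑3‑(prop‑2‑en‑1‑yl)‑6‑[(trimethylsilyl)oxy]bicyclo[3.2.1]octane‑7,8‑dione
Conditions: allylSnBu3 (5 equiv), AIBN (azobisisobutyronitrile, 0.2 equiv), PhH (high concentration), 80 °C
Reagents that add atoms: allyltributylstannane, C=CC[Sn](CCCC)(CCCC)CCCC
Why: Keck radical allylation, in which Bu3Sn• abstracts the phenylselanyl group, the planar secondary C3 radical adds to the allylstannane and the stannyl radical is expelled to carry the chain, as with the analogous secondary iodides of bicyclo[3.3.1]nonane triones; the new bond should form on the face turned away from the C6–C7 bridge, whose endo silyloxy group closes the other face, so the allyl group becomes equatorial (3R) whatever the configuration of the selenide was, and the high stannane concentration is meant to outrun β‑scission of the C1–C2 bond.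

**Step 8**
Reactants: 15 C3‑allyl compound
Product: 16 (1R,3R,5S,6S)‑2,2‑dimethyl‑3,5‑bis(3‑methylbut‑2‑en‑1‑yl)‑6‑(5‑methylfuran‑2‑yl)‑1‑(2‑methylpropanoyl)‑6‑[(trimethylsilyl)oxy]bicyclo[3.2.1]octane‑7,8‑dione
Conditions: 2‑methylbut‑2‑ene (excess), second‑generation Grubbs catalyst RuCl2(H2IMes)(PCy3)(=CHPh) (5 mol %), CH2Cl2, 40 °C
Reagents that add atoms: 2‑methylbut‑2‑ene, CC=C(C)C
Why: Olefin cross‑metathesis of the terminal alkene with excess 2‑methylbut‑2‑ene turns allyl into prenyl; the trisubstituted C5 prenyl group can only undergo degenerate exchange, the 2,5‑disubstituted furan is not a metathesis substrate and no stereocentre is touched.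

**Step 9**
Reactants: 16 C3‑prenyl furan
Product: 18 (1R,3R,5S,6S)‑2,2‑dimethyl‑3,5‑bis(3‑methylbut‑2‑en‑1‑yl)‑1‑(2‑methylpropanoyl)‑6‑[(2Z)‑4‑oxopent‑2‑enoyl]‑6‑[(trimethylsilyl)oxy]bicyclo[3.2.1]octane‑7,8‑dione, via furan endoperoxide 17 (not isolated)
Conditions: O2, hν (visible), tetraphenylporphyrin (cat.), CH2Cl2, −78 °C; then Me2S, −78 → 0 °C, dark
Reagents that add atoms: dioxygen, O=O
Why: [4+2] Cycloaddition of singlet oxygen to the 2,5‑disubstituted furan, which is known to be much faster than the Schenck ene reaction of trisubstituted alkenes such as the two prenyl groups, followed by reduction of endoperoxide 17 with dimethyl sulfide, opens the ring to the cis‑enedione with the Z geometry inherited from the furan, while the silyl ether on O6 prevents hemiketal closure.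

**Step 10**
Reactants: 18 Z‑enedione
Product: 19 (1R,3R,5S,6S)‑6‑[(2Z)‑4‑hydroxy‑4‑methylpent‑2‑enoyl]‑2,2‑dimethyl‑3,5‑bis(3‑methylbut‑2‑en‑1‑yl)‑1‑(2‑methylpropanoyl)‑6‑[(trimethylsilyl)oxy]bicyclo[3.2.1]octane‑7,8‑dione
Conditions: MeTi(OiPr)3 (2 equiv), Et2O, −30 → 0 °C; then H2O
Reagents that add atoms: methyltitanium triisopropoxide, C[Ti](OC(C)C)(OC(C)C)OC(C)C
Why: Chemoselective 1,2‑addition of the non‑basic methyltitanium reagent to the only ketone that is not flanked by a quaternary carbon (the C13 methyl ketone), C7, C8, C9 and C10 each being shielded by fully substituted neighbours; the Z alkene is untouched and no stereocentre is formed because C13 ends with two methyl groups.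

**Step 11**
Reactants: 19 silyl ether of the target
Product: 20 (1R,3R,5S,6S)‑6‑hydroxy‑6‑[(2Z)‑4‑hydroxy‑4‑methylpent‑2‑enoyl]‑2,2‑dimethyl‑3,5‑bis(3‑methylbut‑2‑en‑1‑yl)‑1‑(2‑methylpropanoyl)bicyclo[3.2.1]octane‑7,8‑dione (CNP0190794.1)
Conditions: HF·pyridine, pyridine, THF, 0 °C
Reagents that add atoms: none
Why: Fluoride‑mediated cleavage of the trimethylsilyl ether under buffered, non‑basic conditions frees the C6 hydroxyl without retro‑aldol opening of the β‑hydroxy ketone or acid‑induced loss of the tertiary allylic alcohol, and no stereocentre is touched.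

**Compound list**

1 | 6‑methylhept‑5‑en‑2‑one | CC(=O)CCC=C(C)C | starting material
2 | methyl 2‑methylpropanoate (methyl isobutyrate) | COC(=O)C(C)C | starting material
3 | 2,9‑dimethyldec‑8‑ene‑3,5‑dione | CC(C)C(=O)CC(=O)CCC=C(C)C | intermediate
4 | diethyl oxalate | CCOC(=O)C(=O)OCC | starting material
5 | ethyl 8‑methyl‑3‑(2‑methylpropanoyl)‑2,4‑dioxonon‑7‑enoate (oxalyl triketo ester, not isolated) | CCOC(=O)C(=O)C(C(=O)C(C)C)C(=O)CCC=C(C)C | intermediate
6 | 4‑hydroxy‑5‑(2‑methylpropanoyl)‑2‑(3‑methylbut‑2‑en‑1‑yl)cyclopent‑4‑ene‑1,3‑dione (enol form of the acyl cyclopentanetrione; racemic at the prenyl‑bearing carbon) | CC(C)C(=O)C1=C(O)C(=O)C(CC=C(C)C)C1=O | intermediate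
7 | 1‑bromo‑3‑methylbut‑2‑ene (prenyl bromide) | CC(C)=CCBr | starting material
8 | cohulupone, 4‑hydroxy‑5‑(2‑methylpropanoyl)‑2,2‑bis(3‑methylbut‑2‑en‑1‑yl)cyclopent‑4‑ene‑1,3‑dione (achiral) | CC(C)C(=O)C1=C(O)C(=O)C(CC=C(C)C)(CC=C(C)C)C1=O | intermediate
9 | N‑(phenylselanyl)phthalimide | O=C1c2ccccc2C(=O)N1[Se]c1ccccc1 | starting material
10 | seleniranium ion of 8 (one prenyl group of 8 turned into a (2,2‑dimethyl‑1‑phenylseleniran‑1‑ium‑3‑yl)methyl group; triflate counter‑ion; not isolated) | CC(C)C(=O)C1=C(O)C(=O)[C@](CC=C(C)C)(C[C@H]2[Se+](c3ccccc3)C2(C)C)C1=O | intermediate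
11 | (1R,3R,5R)‑2,2‑dimethyl‑5‑(3‑methylbut‑2‑en‑1‑yl)‑1‑(2‑methylpropanoyl)‑3‑(phenylselanyl)bicyclo[3.2.1]octane‑6,7,8‑trione (selenium equatorial) | c3ccccc3[Se][C@@H]1C[C@]2(CC=C(C)C)C(=O)[C@@](C(=O)C(C)C)(C(=O)C2=O)C1(C)C | intermediate
12 | 2‑methylfuran | Cc1ccco1 | starting material
13 | (1R,3R,5S,6S)‑6‑hydroxy‑2,2‑dimethyl‑5‑(3‑methylbut‑2‑en‑1‑yl)‑6‑(5‑methylfuran‑2‑yl)‑1‑(2‑methylpropanoyl)‑3‑(phenylselanyl)bicyclo[3.2.1]octane‑7,8‑dione (furyl exo, hydroxyl endo) | c3ccccc3[Se][C@@H]1C[C@]2(CC=C(C)C)C(=O)[C@@](C(=O)C(C)C)(C(=O)[C@@]2(O)c4ccc(C)o4)C1(C)C | intermediate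
14 | (1R,3R,5S,6S)‑2,2‑dimethyl‑5‑(3‑methylbut‑2‑en‑1‑yl)‑6‑(5‑methylfuran‑2‑yl)‑1‑(2‑methylpropanoyl)‑3‑(phenylselanyl)‑6‑[(trimethylsilyl)oxy]bicyclo[3.2.1]octane‑7,8‑dione | c3ccccc3[Se][C@@H]1C[C@]2(CC=C(C)C)C(=O)[C@@](C(=O)C(C)C)(C(=O)[C@@]2(O[Si](C)(C)C)c4ccc(C)o4)C1(C)C | intermediate
15 | (1R,3R,5S,6S)‑2,2‑dimethyl‑5‑(3‑methylbut‑2‑en‑1‑yl)‑6‑(5‑methylfuran‑2‑yl)‑1‑(2‑methylpropanoyl)‑3‑(prop‑2‑en‑1‑yl)‑6‑[(trimethylsilyl)oxy]bicyclo[3.2.1]octane‑7,8‑dione (allyl equatorial) | C=CC[C@@H]1C[C@]2(CC=C(C)C)C(=O)[C@@](C(=O)C(C)C)(C(=O)[C@@]2(O[Si](C)(C)C)c3ccc(C)o3)C1(C)C | intermediate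
16 | (1R,3R,5S,6S)‑2,2‑dimethyl‑3,5‑bis(3‑methylbut‑2‑en‑1‑yl)‑6‑(5‑methylfuran‑2‑yl)‑1‑(2‑methylpropanoyl)‑6‑[(trimethylsilyl)oxy]bicyclo[3.2.1]octane‑7,8‑dione | CC(C)=CC[C@@H]1C[C@]2(CC=C(C)C)C(=O)[C@@](C(=O)C(C)C)(C(=O)[C@@]2(O[Si](C)(C)C)c3ccc(C)o3)C1(C)C | intermediate
17 | furan endoperoxide of 16 (the furyl group replaced by a 4‑methyl‑2,3,7‑trioxabicyclo[2.2.1]hept‑5‑en‑1‑yl group; both bridgehead configurations; not isolated) | CC(C)=CC[C@@H]1C[C@]2(CC=C(C)C)C(=O)[C@@](C(=O)C(C)C)(C(=O)[C@@]2(O[Si](C)(C)C)C34C=CC(C)(OO3)O4)C1(C)C | intermediate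
18 | (1R,3R,5S,6S)‑2,2‑dimethyl‑3,5‑bis(3‑methylbut‑2‑en‑1‑yl)‑1‑(2‑methylpropanoyl)‑6‑[(2Z)‑4‑oxopent‑2‑enoyl]‑6‑[(trimethylsilyl)oxy]bicyclo[3.2.1]octane‑7,8‑dione | CC(C)=CC[C@@H]1C[C@]2(CC=C(C)C)C(=O)[C@@](C(=O)C(C)C)(C(=O)[C@@]2(O[Si](C)(C)C)C(=O)/C=C\C(C)=O)C1(C)C | intermediate
19 | (1R,3R,5S,6S)‑6‑[(2Z)‑4‑hydroxy‑4‑methylpent‑2‑enoyl]‑2,2‑dimethyl‑3,5‑bis(3‑methylbut‑2‑en‑1‑yl)‑1‑(2‑methylpropanoyl)‑6‑[(trimethylsilyl)oxy]bicyclo[3.2.1]octane‑7,8‑dione | CC(C)=CC[C@@H]1C[C@]2(CC=C(C)C)C(=O)[C@@](C(=O)C(C)C)(C(=O)[C@@]2(O[Si](C)(C)C)C(=O)/C=C\C(C)(C)O)C1(C)C | intermediate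
20 | (1R,3R,5S,6S)‑6‑hydroxy‑6‑[(2Z)‑4‑hydroxy‑4‑methylpent‑2‑enoyl]‑2,2‑dimethyl‑3,5‑bis(3‑methylbut‑2‑en‑1‑yl)‑1‑(2‑methylpropanoyl)bicyclo[3.2.1]octane‑7,8‑dione (CNP0190794.1) | CC(C)=CC[C@@H]1C[C@]2(CC=C(C)C)C(=O)[C@@](C(=O)C(C)C)(C(=O)[C@@]2(O)C(=O)/C=C\C(C)(C)O)C1(C)C | target

**Step count and risks**

Total step count: 11. Longest linear sequence: 11 steps (1 → 20).

Steps most likely to fail:

Step 4. The copper‑bound enolate may not discriminate well enough between the two enantiotopic prenyl groups (a racemic background closure through the free enol under the triflic acid is possible), and material may stay trapped as O‑cyclised enol ether instead of funnelling to the carbocycle. The fallback sets out from 8 and returns at 15. Compound 8 is cyclised with the stoichiometric enantiopure selenenyl triflate made from bis{2‑[(1S)‑1‑methoxyethyl]phenyl} diselenide (Br2, then AgOTf, CH2Cl2, −78 °C), followed by SnCl4 to move O‑cyclised material to the carbocycle. Selenocyclisation with such enantiopure arylselenenyl triflates and Lewis‑acid‑driven O‑ to C‑isomerisation of seleno‑cyclised β‑dicarbonyl compounds are known reaction types. Because the selenium reagent is itself chiral, the two closures (one for each prenyl group) give diastereomers, which can be separated by chromatography whatever the selectivity. The diastereomer with the (1R,5R) core, (1R,3R,5R)‑3‑({2‑[(1S)‑1‑methoxyethyl]phenyl}selanyl)‑2,2‑dimethyl‑5‑(3‑methylbut‑2‑en‑1‑yl)‑1‑(2‑methylpropanoyl)bicyclo[3.2.1]octane‑6,7,8‑trione F1, is carried through the conditions of steps 5 and 6 to the furyl carbinol F2 and its trimethylsilyl ether F3. The Keck allylation of step 7 then removes the chiral arylselanyl group and gives 15.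

Step 5. The organometallic may attack C7 instead of C6, after which the C7 alkoxide would fragment with loss of the C1–C7 bond (release of a β‑diketone enolate); the C6 alkoxide may also open by retro‑aldol cleavage of C5–C6. The fallback sets out from 11 and 12, returns at 13 and makes no new compound (F0). Neutral 2‑methylfuran itself is used in a Friedel–Crafts hydroxyalkylation of the activated 1,2‑dione (Sc(OTf)3 cat., CH2Cl2, 0 °C), a known reaction of furans with activated 1,2‑dicarbonyl compounds. No alkoxide is formed, so base‑induced fragmentation cannot occur. The weak, sterically sensitive arene nucleophile adds reversibly under the acid, so the less congested C6 exo adduct should accumulate.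

Step 2. Ethoxide may cleave the triacylmethane intermediate by retro‑Claisen reaction before the ring closes, or the ring may close through the isopropyl methine instead of the methylene. The fallback sets out from 7 and returns at 8. Commercial 2‑methyl‑1‑(2,4,6‑trihydroxyphenyl)propan‑1‑one F4 is C‑prenylated three times with 7 (aq. KOH, 0 °C) to colupulone F5. F5 is ring‑contracted by autoxidation (O2, Na2SO3, MeOH, rt), which excises the mono‑prenylated ring carbon as 4‑methylpent‑3‑enoic acid and gives 8. Both operations are established hop‑acid chemistry and bypass steps 1 to 3, so the detour also covers a failure of the C‑prenylation in step 3.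

**Further compounds**

F1 | step 4 | (1R,3R,5R)‑3‑({2‑[(1S)‑1‑methoxyethyl]phenyl}selanyl)‑2,2‑dimethyl‑5‑(3‑methylbut‑2‑en‑1‑yl)‑1‑(2‑methylpropanoyl)bicyclo[3.2.1]octane‑6,7,8‑trione | CO[C@@H](C)c3ccccc3[Se][C@@H]1C[C@]2(CC=C(C)C)C(=O)[C@@](C(=O)C(C)C)(C(=O)C2=O)C1(C)C
F2 | step 4 | (1R,3R,5S,6S)‑6‑hydroxy‑3‑({2‑[(1S)‑1‑methoxyethyl]phenyl}selanyl)‑2,2‑dimethyl‑5‑(3‑methylbut‑2‑en‑1‑yl)‑6‑(5‑methylfuran‑2‑yl)‑1‑(2‑methylpropanoyl)bicyclo[3.2.1]octane‑7,8‑dione | CO[C@@H](C)c3ccccc3[Se][C@@H]1C[C@]2(CC=C(C)C)C(=O)[C@@](C(=O)C(C)C)(C(=O)[C@@]2(O)c4ccc(C)o4)C1(C)C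
F3 | step 4 | (1R,3R,5S,6S)‑3‑({2‑[(1S)‑1‑methoxyethyl]phenyl}selanyl)‑2,2‑dimethyl‑5‑(3‑methylbut‑2‑en‑1‑yl)‑6‑(5‑methylfuran‑2‑yl)‑1‑(2‑methylpropanoyl)‑6‑[(trimethylsilyl)oxy]bicyclo[3.2.1]octane‑7,8‑dione | CO[C@@H](C)c3ccccc3[Se][C@@H]1C[C@]2(CC=C(C)C)C(=O)[C@@](C(=O)C(C)C)(C(=O)[C@@]2(O[Si](C)(C)C)c4ccc(C)o4)C1(C)C
F0 | step 5 | none | none
F4 | step 2 | 2‑methyl‑1‑(2,4,6‑trihydroxyphenyl)propan‑1‑one | CC(C)C(=O)c1c(O)cc(O)cc1O
F5 | step 2 | colupulone, 3,5‑dihydroxy‑4,6,6‑tris(3‑methylbut‑2‑en‑1‑yl)‑2‑(2‑methylpropanoyl)cyclohexa‑2,4‑dien‑1‑one | CC(C)C(=O)C1=C(O)C(CC=C(C)C)=C(O)C(CC=C(C)C)(CC=C(C)C)C1=O
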